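**Retrosynthetic overview**
1. The target is a symmetric biphenyl. Both acids are traced back to silyl-protected 3-hydroxypropyl chains and both phenols to benzyl ethers.
2. Key disconnection: ring B carries on three adjacent carbons the ring A aryl group (C1), a hydroxyl (C2) and a methoxy group (C3). The C1(ring A)–C1(ring B) bond and the C2(ring B)–O bond are cut together across a 3-methoxy-5-alkylbenzyne. An aryl Grignard adds to it meta to the methoxy group and the ortho carbanion is then oxygenated.
3. The ring A Grignard precursor and the ring B aryne precursor both come from one iodophenol, obtained from dihydroferulic acid by reduction and ortho-iodination.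
4. No ring is formed: both benzene rings come intact from dihydroferulic acid and are joined in the key step.

Key step: step 7

Remark: the target has no stereocentre, and with a single ortho substituent beside the biaryl bond on each ring the axis rotates freely, so no stereocontrol is needed.
Remark on locants: ring A enters as the Grignard reagent and ring B is generated as the aryne; locants quoted with a ring letter count from the biaryl carbon (C1) of that ring.

**Route**

Step 1
Reactants: 1 dihydroferulic acid, 3-(4-hydroxy-3-methoxyphenyl)propanoic acid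
Product: 2 3-(4-hydroxy-3-methoxyphenyl)propan-1-ol
Conditions: BH3·THF (excess), THF, 0 °C to rt; then H2O, dilute HCl
Reagents that add atoms: none
Why: Borane reduction of a carboxylic acid proceeds through an acyloxyborane, and the phenol is only converted into a borate that hydrolyses on work-up.

Step 2
Reactants: 2 3-(4-hydroxy-3-methoxyphenyl)propan-1-ol
Product: 3 3-(4-hydroxy-3-iodo-5-methoxyphenyl)propan-1-ol
Conditions: I2, KI, NaHCO3, H2O/MeOH, 0 °C to rt
Reagents that add atoms: iodine, II
Why: Electrophilic aromatic iodination under bicarbonate runs through the phenoxide, whose para carbon carries the chain and whose other ortho carbon carries the methoxy group, so iodine should enter only at the free carbon next to the hydroxyl.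

Step 3
Reactants: 3 3-(4-hydroxy-3-iodo-5-methoxyphenyl)propan-1-ol
Product: 4 3-[4-(benzyloxy)-3-iodo-5-methoxyphenyl]propan-1-ol
Conditions: BnBr, K2CO3, acetone, reflux
Reagents that add atoms: benzyl bromide, BrCc1ccccc1
Why: Williamson etherification; K2CO3 deprotonates only the phenol, so the phenoxide is benzylated and the primary alcohol stays free.

Step 4
Reactants: 4 3-[4-(benzyloxy)-3-iodo-5-methoxyphenyl]propan-1-ol
Product: 5 {3-[4-(benzyloxy)-3-iodo-5-methoxyphenyl]propoxy}(tert-butyl)dimethylsilane
Conditions: TBSCl, imidazole, CH2Cl2, rt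
Reagents that add atoms: tert-butyldimethylsilyl chloride, CC(C)(C)[Si](C)(C)Cl
Why: Imidazole-promoted silylation of a primary alcohol; the aryl iodide and benzyl ether are inert.

Step 5
Reactants: 3 3-(4-hydroxy-3-iodo-5-methoxyphenyl)propan-1-ol
Product: 6 4-(3-hydroxypropyl)-2-iodo-6-methoxyphenyl 4-chlorobenzenesulfonate
Conditions: 4-ClC6H4SO2Cl (1.05 equiv), K2CO3, acetone, 0 °C to rt
Reagents that add atoms: 4-chlorobenzenesulfonyl chloride, O=S(=O)(Cl)c1ccc(Cl)cc1
Why: Schotten–Baumann-type sulfonylation of the phenoxide should be chemoselective, because the aliphatic alcohol is not deprotonated by carbonate and reacts only slowly with a sulfonyl chloride without an amine catalyst.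

Step 6
Reactants: 6 4-(3-hydroxypropyl)-2-iodo-6-methoxyphenyl 4-chlorobenzenesulfonate
Product: 7 4-[3-(tert-butyldimethylsilyloxy)propyl]-2-iodo-6-methoxyphenyl 4-chlorobenzenesulfonate
Conditions: TBSCl, imidazole, CH2Cl2, rt
Reagents that add atoms: tert-butyldimethylsilyl chloride, CC(C)(C)[Si](C)(C)Cl
Why: Imidazole-promoted silylation of the primary alcohol; the aryl sulfonate and aryl iodide are stable to these conditions.

Step 7
Reactants: 5 {3-[4-(benzyloxy)-3-iodo-5-methoxyphenyl]propoxy}(tert-butyl)dimethylsilane; 7 4-[3-(tert-butyldimethylsilyloxy)propyl]-2-iodo-6-methoxyphenyl 4-chlorobenzenesulfonate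
Product: 13 2'-(benzyloxy)-3,3'-dimethoxy-5,5'-bis[3-(tert-butyldimethylsilyloxy)propyl]biphenyl-2-ol, via ring A arylmagnesium chloride 8 (not isolated), via 2-magnesiated aryl sulfonate 9 (not isolated), via 3-methoxy-5-alkylbenzyne 10 (not isolated), via 2-biarylmagnesium chloride 11 (not isolated), via dimethyl biarylboronate 12 (not isolated)
Conditions: (a) 5 (1.3 equiv), iPrMgCl·LiCl (slight deficit), THF, 0 °C; (b) 7, iPrMgCl·LiCl (1.0 equiv), THF, −78 °C; (c) solution of 8 added to 9 at −78 °C, then warmed to rt; (d) B(OMe)3, 0 °C to rt; (e) 30% aq. H2O2, 0 °C to rt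
Reagents that add atoms: hydrogen peroxide, OO
Why: Iodine–magnesium exchange at −78 °C turns 7 into the 2-magnesiated sulfonate 9, which on warming loses the magnesium sulfonate to give aryne 10 with its triple bond between C1 and C2 of ring B; Grignard 8, made from 5 by the same exchange, adds its carbon to C1, forming the biaryl bond and leaving magnesium on C2 in 11. Borylation of 11 with B(OMe)3 gives 12, and H2O2 oxidises the C–B bond by 1,2-migration of the aryl group from boron to oxygen, so the hydroxyl should appear on the carbon that carried magnesium. The closest known reaction type is the addition of arylmagnesium halides to arynes released from 2-magnesiated aryl sulfonates or 1,2-dihaloarenes with electrophilic trapping of the 2-biarylmagnesium, as used for biarylphosphine ligands, joined to the standard borate–peroxide conversion of an aryl Grignard into a phenol. No ring is closed and no stereocentre is formed. The step needs regioselective attack on the unsymmetrical aryne: the methoxy group on C3 withdraws electron density through the sigma framework, makes C1 the more electrophilic terminus and stabilises the carbanion developing on the adjacent C2, so the aryl group should enter meta and the oxygen ortho to the methoxy group. Chemoselectivity rests on completing the exchange on 7 at −78 °C before 8 is added, so that no alkyl Grignard competes for the aryne, and on the silyl ether chains, which are inert to organomagnesium reagents.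

Step 8
Reactants: 13 2'-(benzyloxy)-3,3'-dimethoxy-5,5'-bis[3-(tert-butyldimethylsilyloxy)propyl]biphenyl-2-ol
Product: 14 2,2'-bis(benzyloxy)-3,3'-dimethoxy-5,5'-bis[3-(tert-butyldimethylsilyloxy)propyl]biphenyl
Conditions: BnBr, K2CO3, DMF, 50 °C
Reagents that add atoms: benzyl bromide, BrCc1ccccc1
Why: Williamson etherification of the hindered phenoxide in a dipolar aprotic solvent; it masks the phenol against the later oxidation and makes the molecule symmetric.

Step 9
Reactants: 14 2,2'-bis(benzyloxy)-3,3'-dimethoxy-5,5'-bis[3-(tert-butyldimethylsilyloxy)propyl]biphenyl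
Product: 15 3,3'-[6,6'-bis(benzyloxy)-5,5'-dimethoxybiphenyl-3,3'-diyl]di(propan-1-ol)
Conditions: Bu4NF, THF, rt
Reagents that add atoms: none
Why: Fluoride-induced desilylation cleaves both primary silyl ethers through Si–F bond formation and leaves the benzyl ethers untouched.

Step 10
Reactants: 15 3,3'-[6,6'-bis(benzyloxy)-5,5'-dimethoxybiphenyl-3,3'-diyl]di(propan-1-ol)
Product: 16 3,3'-[6,6'-bis(benzyloxy)-5,5'-dimethoxybiphenyl-3,3'-diyl]dipropanoic acid
Conditions: TEMPO (cat.), NaOCl (cat.), NaClO2, MeCN/sodium phosphate buffer pH 6.7, 35 °C; then acidify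
Reagents that add atoms: sodium chlorite, [Na+].[O-]Cl=O
Why: Anelli-type oxoammonium oxidation of the primary alcohols to aldehydes is followed in the same pot by chlorite oxidation to the acids, with only catalytic hypochlorite present so that chlorination of the alkoxyarene rings is limited.

Step 11
Reactants: 16 3,3'-[6,6'-bis(benzyloxy)-5,5'-dimethoxybiphenyl-3,3'-diyl]dipropanoic acid
Product: 17 3,3'-(6,6'-dihydroxy-5,5'-dimethoxybiphenyl-3,3'-diyl)dipropanoic acid
Conditions: H2 (1 atm), palladium on carbon (Pd/C), MeOH/EtOAc, rt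
Reagents that add atoms: none
Why: Catalytic hydrogenolysis cleaves both aryl benzyl ethers to the phenols, and the acids, methoxy groups and biaryl are inert.

**Compound list**
1 | dihydroferulic acid, 3-(4-hydroxy-3-methoxyphenyl)propanoic acid | COc1cc(CCC(=O)O)ccc1O | starting material
2 | 3-(4-hydroxy-3-methoxyphenyl)propan-1-ol | COc1cc(CCCO)ccc1O | intermediate
3 | 3-(4-hydroxy-3-iodo-5-methoxyphenyl)propan-1-ol | COc1cc(CCCO)cc(I)c1O | intermediate
4 | 3-[4-(benzyloxy)-3-iodo-5-methoxyphenyl]propan-1-ol | COc1cc(CCCO)cc(I)c1OCc1ccccc1 | intermediate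
5 | {3-[4-(benzyloxy)-3-iodo-5-methoxyphenyl]propoxy}(tert-butyl)dimethylsilane | COc1cc(CCCO[Si](C)(C)C(C)(C)C)cc(I)c1OCc1ccccc1 | intermediate
6 | 4-(3-hydroxypropyl)-2-iodo-6-methoxyphenyl 4-chlorobenzenesulfonate | COc1cc(CCCO)cc(I)c1OS(=O)(=O)c1ccc(Cl)cc1 | intermediate
7 | 4-[3-(tert-butyldimethylsilyloxy)propyl]-2-iodo-6-methoxyphenyl 4-chlorobenzenesulfonate | COc1cc(CCCO[Si](C)(C)C(C)(C)C)cc(I)c1OS(=O)(=O)c1ccc(Cl)cc1 | intermediate
8 | {2-(benzyloxy)-3-methoxy-5-[3-(tert-butyldimethylsilyloxy)propyl]phenyl}magnesium chloride (ring A Grignard, LiCl complex) | COc1cc(CCCO[Si](C)(C)C(C)(C)C)cc([Mg]Cl)c1OCc1ccccc1 | intermediate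
9 | 2-(chloromagnesio)-6-methoxy-4-[3-(tert-butyldimethylsilyloxy)propyl]phenyl 4-chlorobenzenesulfonate | COc1cc(CCCO[Si](C)(C)C(C)(C)C)cc([Mg]Cl)c1OS(=O)(=O)c1ccc(Cl)cc1 | intermediate
10 | 3-methoxy-5-[3-(tert-butyldimethylsilyloxy)propyl]benzyne | COC1=CC(CCCO[Si](C)(C)C(C)(C)C)=CC#C1 | intermediate
11 | {2'-(benzyloxy)-3,3'-dimethoxy-5,5'-bis[3-(tert-butyldimethylsilyloxy)propyl]biphenyl-2-yl}magnesium chloride | COc1cc(CCCO[Si](C)(C)C(C)(C)C)cc(-c2cc(CCCO[Si](C)(C)C(C)(C)C)cc(OC)c2OCc2ccccc2)c1[Mg]Cl | intermediate
12 | dimethyl {2'-(benzyloxy)-3,3'-dimethoxy-5,5'-bis[3-(tert-butyldimethylsilyloxy)propyl]biphenyl-2-yl}boronate | COc1cc(CCCO[Si](C)(C)C(C)(C)C)cc(-c2cc(CCCO[Si](C)(C)C(C)(C)C)cc(OC)c2OCc2ccccc2)c1B(OC)OC | intermediate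
13 | 2'-(benzyloxy)-3,3'-dimethoxy-5,5'-bis[3-(tert-butyldimethylsilyloxy)propyl]biphenyl-2-ol | COc1cc(CCCO[Si](C)(C)C(C)(C)C)cc(-c2cc(CCCO[Si](C)(C)C(C)(C)C)cc(OC)c2OCc2ccccc2)c1O | intermediate
14 | 2,2'-bis(benzyloxy)-3,3'-dimethoxy-5,5'-bis[3-(tert-butyldimethylsilyloxy)propyl]biphenyl | COc1cc(CCCO[Si](C)(C)C(C)(C)C)cc(-c2cc(CCCO[Si](C)(C)C(C)(C)C)cc(OC)c2OCc2ccccc2)c1OCc1ccccc1 | intermediate
15 | 3,3'-[6,6'-bis(benzyloxy)-5,5'-dimethoxybiphenyl-3,3'-diyl]di(propan-1-ol) | COc1cc(CCCO)cc(-c2cc(CCCO)cc(OC)c2OCc2ccccc2)c1OCc1ccccc1 | intermediate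
16 | 3,3'-[6,6'-bis(benzyloxy)-5,5'-dimethoxybiphenyl-3,3'-diyl]dipropanoic acid | COc1cc(CCC(=O)O)cc(-c2cc(CCC(=O)O)cc(OC)c2OCc2ccccc2)c1OCc1ccccc1 | intermediate
17 | 3,3'-(6,6'-dihydroxy-5,5'-dimethoxybiphenyl-3,3'-diyl)dipropanoic acid | COc1cc(CCC(=O)O)cc(-c2cc(CCC(=O)O)cc(OC)c2O)c1O | target

**Step count**
Total: 11 steps. Longest linear sequence: 9 steps (steps 1, 2, 3, 4, 7, 8, 9, 10, 11; the branch through steps 5 and 6 is equally long).

**Steps most likely to fail**

Step 7. The aryl Grignard may add to the aryne with incomplete regiocontrol, the 2-biarylmagnesium may add to further aryne and give oligomers, or the hindered arylmagnesium may be borylated only partly. The fallback gives up the aryne and sets out from 5. Iodine–magnesium exchange on part of 5 (iPrMgCl·LiCl, THF, 0 °C) and quenching with 2-isopropoxy-4,4,5,5-tetramethyl-1,3,2-dioxaborolane should give 2-{2-(benzyloxy)-3-methoxy-5-[3-(tert-butyldimethylsilyloxy)propyl]phenyl}-4,4,5,5-tetramethyl-1,3,2-dioxaborolane F1. Suzuki–Miyaura coupling of this boronate with a second portion of 5 (Pd(OAc)2, SPhos, K3PO4, toluene/H2O, 80 °C) should give the symmetric biaryl directly. The fallback comes back to the route at 14, so that 7 and step 8 are not needed.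

Step 5. The primary hydroxyl may be sulfonylated in competition, or the phenoxide flanked by iodine and methoxy may react sluggishly, giving mixtures. The fallback sets out from 3 and separates the two hydroxyls by silyl chemistry. Excess TBSCl and imidazole in DMF should give tert-butyl{3-[4-(tert-butyldimethylsilyloxy)-3-iodo-5-methoxyphenyl]propoxy}dimethylsilane F2. K2CO3 in MeOH then cleaves only the aryl silyl ether to give 4-[3-(tert-butyldimethylsilyloxy)propyl]-2-iodo-6-methoxyphenol F3; if the hindered phenol resists silylation, this compound forms directly. Sulfonylation with 4-chlorobenzenesulfonyl chloride, Et3N and catalytic DMAP in CH2Cl2 brings the fallback back to the route at 7.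

Step 10. Hypochlorite may chlorinate the electron-rich alkoxyarene rings, or the oxidation may stall at the aldehyde stage. The fallback sets out from 15 and splits the oxidation into two isolated stages. Dess–Martin periodinane in CH2Cl2 with NaHCO3 should give 3,3'-[6,6'-bis(benzyloxy)-5,5'-dimethoxybiphenyl-3,3'-diyl]dipropanal F4. Pinnick oxidation (NaClO2, NaH2PO4, 2-methyl-2-butene as chlorine scavenger, tBuOH/H2O) then brings the fallback back to the route at 16.

**Further compounds**
F1 | step 7 | 2-{2-(benzyloxy)-3-methoxy-5-[3-(tert-butyldimethylsilyloxy)propyl]phenyl}-4,4,5,5-tetramethyl-1,3,2-dioxaborolane | COc1cc(CCCO[Si](C)(C)C(C)(C)C)cc(B2OC(C)(C)C(C)(C)O2)c1OCc1ccccc1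
F2 | step 5 | tert-butyl{3-[4-(tert-butyldimethylsilyloxy)-3-iodo-5-methoxyphenyl]propoxy}dimethylsilane | COc1cc(CCCO[Si](C)(C)C(C)(C)C)cc(I)c1O[Si](C)(C)C(C)(C)C
F3 | step 5 | 4-[3-(tert-butyldimethylsilyloxy)propyl]-2-iodo-6-methoxyphenol | COc1cc(CCCO[Si](C)(C)C(C)(C)C)cc(I)c1O
F4 | step 10 | 3,3'-[6,6'-bis(benzyloxy)-5,5'-dimethoxybiphenyl-3,3'-diyl]dipropanal | COc1cc(CCC=O)cc(-c2cc(CCC=O)cc(OC)c2OCc2ccccc2)c1OCc1ccccc1
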